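**Retrosynthetic overview**

1. Eudesmane numbering is used (C1 CHBr, C4 C(OH)CH3, C5/C10 ring fusion, C6 CHOAc, C7 CH‑iPr; α is the face of H5 and the C7 isopropyl group, β that of the C10 methyl). Enabling feature: in ring A, C1–C2–C3 are contiguous and the C1–Br and C3–C4 bonds are 1,3‑related, so they are the two ends of a 1,3‑addition across a cyclopropane C1–C2–C3; O4 and O6 are 1,3‑syn on C4–C5–C6 and can share one metal.
2. C6–OAc ⇒ bromo diol; ring A ⇒ the C3–C4 and C1–Br bonds are made together by bromide‑terminated attack of a C10 cyclopropyl group on the chelated C4 methyl ketone of a monocyclic β‑hydroxy ketone.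
3. β‑Hydroxy ketone ⇒ 1,3‑syn diol (chemoselective oxidation) ⇒ boron aldol with in situ reduction (C4–C5 bond, C6 carbinol) ⇒ conjugate addition of cyclopropyl to (R)‑piperitone (C1–C10 bond, quaternary C10).
4. Ring order: ring B comes intact from piperitone, with C7; ring A is formed last, in the key step.

Key step: step 4

Remark: natural (R)‑(−)‑piperitone is assumed to be used in enantiomerically enriched form; its C7 stereocentre is the only source of absolute configuration.

**Route**

Step 1
Reactants: 1 (R)‑(−)‑piperitone [(6R)‑3‑methyl‑6‑(propan‑2‑yl)cyclohex‑2‑en‑1‑one]; 2 cyclopropylmagnesium bromide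
Product: 4 (3R,6R)‑3‑cyclopropyl‑3‑methyl‑6‑(propan‑2‑yl)cyclohexan‑1‑one, via bromomagnesium enolate 3 (not isolated)
Conditions: 2 (1.5 equiv), CuBr·SMe2 (10 mol%), THF, −40 to −20 °C; sat. aq. NH4Cl
Reagents that add atoms: cyclopropylmagnesium bromide (2), Br[Mg]C1CC1
Why: Copper‑catalysed conjugate addition of a Grignard reagent to a β,β‑disubstituted cyclohexenone should build quaternary C10 by antiparallel (axial) attack on the half‑chair that keeps the C7 isopropyl group pseudo‑equatorial, which places cyclopropyl cis to isopropyl, while C7 is untouched because enolate 3 forms only toward C5.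

Step 2
Reactants: 4 (3R,6R)‑3‑cyclopropyl‑3‑methyl‑6‑(propan‑2‑yl)cyclohexan‑1‑one; 5 acetaldehyde
Product: 8 (1S,2R,3S,6R)‑3‑cyclopropyl‑2‑[(1R)‑1‑hydroxyethyl]‑3‑methyl‑6‑(propan‑2‑yl)cyclohexan‑1‑ol, via dicyclohexylboron enolate 6 (not isolated), via boron aldolate 7 (not isolated)
Conditions: (c‑C6H11)2BCl, Et3N, Et2O, 0 °C; 5, −78 °C; LiBH4, −78 °C; H2O2, MeOH, aq. NaOH, 0 °C
Reagents that add atoms: acetaldehyde (5), CC=O; chlorodicyclohexylborane, ClB(C1CCCCC1)C1CCCCC1 (its boron is carried only by 6 and 7)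
Why: Boron aldol addition with in situ LiBH4 reduction of the aldolate: the E‑configured enolate 6, formed at the less hindered C5 methylene, should add to acetaldehyde through a Zimmerman–Traxler chair on the face opposite the cis‑disposed cyclopropyl and isopropyl groups (C5 side chain β, anti relation at C4), and external hydride should then attack the six‑membered boron chelate 7 axially and anti to the axial C7 isopropyl group, giving the 1,3‑syn diol with the C6 hydroxyl α.

Step 3
Reactants: 8 (1S,2R,3S,6R)‑3‑cyclopropyl‑2‑[(1R)‑1‑hydroxyethyl]‑3‑methyl‑6‑(propan‑2‑yl)cyclohexan‑1‑ol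
Product: 9 1‑[(1S,2S,5R,6S)‑2‑cyclopropyl‑6‑hydroxy‑2‑methyl‑5‑(propan‑2‑yl)cyclohexyl]ethan‑1‑one
Conditions: TEMPO (10 mol%), PhI(OAc)2 (1.1 equiv), CH2Cl2, 0 °C to rt
Reagents that add atoms: none
Why: Oxoammonium oxidation depends on steric access to the carbinol C–H, so the side‑chain methyl carbinol at C4 should be oxidised in preference to the ring carbinol at C6, whose axial C–H is flanked by C5, C7 and the syn‑axial C10 methyl; no stereocentre is formed and C5 is not enolised under these near‑neutral conditions.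

Step 4
Reactants: 9 1‑[(1S,2S,5R,6S)‑2‑cyclopropyl‑6‑hydroxy‑2‑methyl‑5‑(propan‑2‑yl)cyclohexyl]ethan‑1‑one
Product: 12 bromo diol (1R,4R,4aR,7R,8S,8aS)‑4‑bromo‑1,4a‑dimethyl‑7‑(propan‑2‑yl)decahydronaphthalene‑1,8‑diol, via titanium chelate 10 (not isolated), via titanium diolate 11 (not isolated)
Conditions: TiBr4 (1.2 equiv), 2,6‑di‑tert‑butyl‑4‑methylpyridine (1.2 equiv), CH2Cl2, −78 to −30 °C; aq. NaHCO3
Reagents that add atoms: titanium tetrabromide, Br[Ti](Br)(Br)Br
Why: Proposed new method: the C6 hydroxyl becomes a tribromotitanium alkoxide that chelates and activates the C4 ketone (10); one methylene of the equatorial C10 cyclopropyl group (the future C3) attacks the carbonyl carbon as a σ‑nucleophile while its bond to the substituted carbon C1 breaks, and bromide from the titanium centre captures the developing C1 cation, so that a carbon electrophile and bromide add 1,3 across the three‑membered ring. The closest known reaction types are the TiBr4‑mediated halo‑Prins cyclisation of alkenes onto activated carbonyl groups and the Friedel–Crafts‑type 1,3‑haloacylation and ring‑opening 1,3‑dibromination of simple cyclopropanes, which also place halide on the more substituted carbon with inversion; new here is an unactivated cyclopropane as terminator toward a chelated ketone. Ring A closes in a 6‑exo‑trig sense at the carbonyl (the cleaved C1–C3 bond lies inside the new ring) through a chair trans‑fused to the chair of ring B. C4 is controlled by the six‑membered O6–Ti–O4 chelate, which holds the carbonyl oxygen on the C6 side so that O4 becomes equatorial (α) and the methyl axial (β); C1 is controlled by backside entry of bromide antiperiplanar to the breaking C1–C3 bond, which is the equatorial direction of the chair (1β‑Br), and C5, C6, C7 and C10 are not touched. The step needs opening toward the more substituted carbon C1, no 1,2‑shift from quaternary C10, no capture by O4 and no protolytic opening of the cyclopropane: the chair leaves no C10 substituent antiperiplanar to the breaking bond and keeps equatorial O4 away from C1, the gem‑disubstitution at C10 and the internal chelate activation favour closure, and the hindered pyridine removes HBr.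

Step 5
Reactants: 12 bromo diol (1R,4R,4aR,7R,8S,8aS)‑4‑bromo‑1,4a‑dimethyl‑7‑(propan‑2‑yl)decahydronaphthalene‑1,8‑diol
Product: 13 austradiol acetate, (1S,2R,4aR,5R,8R,8aS)‑5‑bromo‑8‑hydroxy‑4a,8‑dimethyl‑2‑(propan‑2‑yl)decahydronaphthalen‑1‑yl acetate
Conditions: Ac2O, pyridine, DMAP (cat.), CH2Cl2, 0 °C to rt
Reagents that add atoms: acetic anhydride, CC(=O)OC(C)=O
Why: DMAP‑catalysed acylation should esterify only the secondary equatorial C6 hydroxyl, the tertiary C4 hydroxyl being inert under these conditions, and no stereocentre is affected.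

**Compound list**

1 | (R)‑(−)‑piperitone, (6R)‑3‑methyl‑6‑(propan‑2‑yl)cyclohex‑2‑en‑1‑one | CC1=CC(=O)[C@@H](C(C)C)CC1 | starting material
2 | cyclopropylmagnesium bromide | Br[Mg]C1CC1 | starting material
3 | bromomagnesium enolate of 4 (enolate double bond C5=C6; cyclopropyl cis to isopropyl) | Br[Mg]OC1=C[C@](C)(C2CC2)CC[C@@H]1C(C)C | intermediate
4 | (3R,6R)‑3‑cyclopropyl‑3‑methyl‑6‑(propan‑2‑yl)cyclohexan‑1‑one | O=C1[C@@H](C(C)C)CC[C@@](C)(C2CC2)C1 | intermediate
5 | acetaldehyde | CC=O | starting material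
6 | dicyclohexylboron enolate of 4 (enolate double bond C5=C6) | C3CCCCC3B(C4CCCCC4)OC1=C[C@](C)(C2CC2)CC[C@@H]1C(C)C | intermediate
7 | O‑dicyclohexylboryl derivative of the anti aldol (2R,3S,6R)‑3‑cyclopropyl‑2‑[(1R)‑1‑hydroxyethyl]‑3‑methyl‑6‑(propan‑2‑yl)cyclohexan‑1‑one | O=C1[C@@H](C(C)C)CC[C@@](C)(C2CC2)[C@@H]1[C@@H](C)OB(C3CCCCC3)C3CCCCC3 | intermediate
8 | (1S,2R,3S,6R)‑3‑cyclopropyl‑2‑[(1R)‑1‑hydroxyethyl]‑3‑methyl‑6‑(propan‑2‑yl)cyclohexan‑1‑ol (1,3‑syn diol; 6α‑OH) | O[C@H]1[C@@H](C(C)C)CC[C@@](C)(C2CC2)[C@@H]1[C@@H](C)O | intermediate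
9 | 1‑[(1S,2S,5R,6S)‑2‑cyclopropyl‑6‑hydroxy‑2‑methyl‑5‑(propan‑2‑yl)cyclohexyl]ethan‑1‑one | O[C@H]1[C@@H](C(C)C)CC[C@@](C)(C2CC2)[C@@H]1C(C)=O | intermediate
10 | tribromotitanium alkoxide of 9 (titanium chelated by the C4 ketone) | Br[Ti](Br)(Br)O[C@H]1[C@@H](C(C)C)CC[C@@](C)(C2CC2)[C@@H]1C(C)=O | intermediate
11 | cyclic dibromotitanium 4,6‑diolate of 12 | Br[Ti]1(Br)O[C@H]2[C@@H](C(C)C)CC[C@@]3(C)[C@H](Br)CC[C@@](C)(O1)[C@H]23 | intermediate
12 | (1R,4R,4aR,7R,8S,8aS)‑4‑bromo‑1,4a‑dimethyl‑7‑(propan‑2‑yl)decahydronaphthalene‑1,8‑diol (eudesmane numbering: 1β‑Br, 4α‑OH, 4β‑CH3, 5α‑H, 6α‑OH, 7α‑iPr, 10β‑CH3) | O[C@H]1[C@@H](C(C)C)CC[C@@]2(C)[C@H](Br)CC[C@@](C)(O)[C@H]12 | intermediate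
13 | austradiol acetate, (1S,2R,4aR,5R,8R,8aS)‑5‑bromo‑8‑hydroxy‑4a,8‑dimethyl‑2‑(propan‑2‑yl)decahydronaphthalen‑1‑yl acetate | CC(=O)O[C@H]1[C@@H](C(C)C)CC[C@@]2(C)[C@H](Br)CC[C@@](C)(O)[C@H]12 | target

**Count and risk**

Total step count: 5. Longest linear sequence: 5 steps, from 1.

Steps most likely to fail:

1. Step 4 (proposed new method). The cyclopropane σ‑bond may not attack the chelated ketone before retro‑aldol cleavage sets in, or the developing C1 cation may undergo a 1,2‑shift or lose a proton instead of capturing bromide. The fallback keeps the same C3–C4 closure but uses an acylium ion, for which Friedel–Crafts‑type 1,3‑haloacylation of simple cyclopropanes is known, and installs the C4 carbinol afterwards. It sets out from 9: haloform cleavage of the methyl ketone (NaOBr, dioxane–water, 0 °C) should give the hydroxy acid F1; acetylation (Ac2O, pyridine) gives the acetoxy acid F2; oxalyl bromide gives the acid bromide F3, which with AlBr3 (CH2Cl2, −78 °C) should close ring A through the same chair to the 1β‑bromo 4‑ketone F4. Methylenation with Zn/CH2Br2/TiCl4 gives the exocyclic alkene F5, and Mukaiyama hydration [Co(acac)2, PhSiH3, O2] is expected to deliver oxygen on the α face, away from the syn‑axial C10 methyl. The route is rejoined at 13.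

2. Step 2. Facial selectivity may be poor in the external hydride attack on the boron aldolate, where the syn‑axial C10 methyl opposes the desired trajectory, or in the aldol addition itself. The fallback delivers hydride internally instead. It sets out from 4: LiN(iPr)2 and Me3SiCl (THF, −78 °C) give the less substituted trimethylsilyl enol ether F6. Fluoride‑promoted aldol addition to acetaldehyde with [(Me2N)3S][Me3SiF2] (THF, −78 °C), which is syn‑selective through an open transition state whatever the enolate geometry, gives after mild acid the syn aldol F7. Evans–Saksena reduction with Me4NBH(OAc)3 (MeCN–AcOH, −30 °C) then transfers hydride intramolecularly from the C4 oxygen and should give the 1,3‑anti diol F8, the C4 epimer of 8 with the same 6α‑hydroxyl. Oxidation of F8 under the conditions of step 3 removes the C4 stereocentre and comes back to the route at 9.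

3. Step 3. Chemoselectivity may be lost, through oxidation of the ring carbinol or over‑oxidation to the β‑diketone. The fallback masks the ring hydroxyl first. It sets out from 8: 4‑methoxybenzaldehyde dimethyl acetal with catalytic camphorsulfonic acid (CH2Cl2) gives the six‑membered acetal F9. iBu2AlH (CH2Cl2, −78 to 0 °C) should open it at the less hindered oxygen, leaving the 4‑methoxybenzyl ether on O6 and a free C4 hydroxyl in F10. Dess–Martin oxidation gives the ketone F11, and DDQ (CH2Cl2–pH 7 buffer) removes the ether and returns to the route at 9.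

Further compounds
F1 | step 4 | (1S,2S,5R,6S)‑2‑cyclopropyl‑6‑hydroxy‑2‑methyl‑5‑(propan‑2‑yl)cyclohexane‑1‑carboxylic acid | O[C@H]1[C@@H](C(C)C)CC[C@@](C)(C2CC2)[C@@H]1C(O)=O
F2 | step 4 | 6‑O‑acetate of F1, (1S,2S,5R,6S)‑6‑acetoxy‑2‑cyclopropyl‑2‑methyl‑5‑(propan‑2‑yl)cyclohexane‑1‑carboxylic acid | CC(=O)O[C@H]1[C@@H](C(C)C)CC[C@@](C)(C2CC2)[C@@H]1C(O)=O
F3 | step 4 | acid bromide of F2 | CC(=O)O[C@H]1[C@@H](C(C)C)CC[C@@](C)(C2CC2)[C@@H]1C(Br)=O
F4 | step 4 | 6α‑acetoxy‑1β‑bromo‑7α‑isopropyl‑15‑nor‑eudesman‑4‑one (trans‑decalin, 10β‑methyl) | CC(=O)O[C@H]1[C@@H](C(C)C)CC[C@@]2(C)[C@H](Br)CCC(=O)[C@H]12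
F5 | step 4 | 6α‑acetoxy‑1β‑bromo‑7α‑isopropyl‑eudesm‑4(15)‑ene (trans‑decalin, 10β‑methyl) | CC(=O)O[C@H]1[C@@H](C(C)C)CC[C@@]2(C)[C@H](Br)CCC(=C)[C@H]12
F6 | step 2 | trimethylsilyl enol ether of 4 (double bond C5=C6) | C[Si](C)(C)OC1=C[C@](C)(C2CC2)CC[C@@H]1C(C)C
F7 | step 2 | syn aldol (2R,3S,6R)‑3‑cyclopropyl‑2‑[(1S)‑1‑hydroxyethyl]‑3‑methyl‑6‑(propan‑2‑yl)cyclohexan‑1‑one | O=C1[C@@H](C(C)C)CC[C@@](C)(C2CC2)[C@@H]1[C@H](C)O
F8 | step 2 | 1,3‑anti diol (1S,2R,3S,6R)‑3‑cyclopropyl‑2‑[(1S)‑1‑hydroxyethyl]‑3‑methyl‑6‑(propan‑2‑yl)cyclohexan‑1‑ol | O[C@H]1[C@@H](C(C)C)CC[C@@](C)(C2CC2)[C@@H]1[C@H](C)O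
F9 | step 3 | 4‑methoxybenzylidene acetal of 8 (aryl equatorial on the 1,3‑dioxane) | COc1ccc(cc1)[C@H]1O[C@H]2[C@@H](C(C)C)CC[C@@](C)(C3CC3)[C@@H]2[C@@H](C)O1
F10 | step 3 | 6‑O‑(4‑methoxybenzyl) ether of 8 with free C4 hydroxyl | COc1ccc(CO[C@H]2[C@@H](C(C)C)CC[C@@](C)(C3CC3)[C@@H]2[C@@H](C)O)cc1
F11 | step 3 | 6‑O‑(4‑methoxybenzyl) ether of 9 | COc1ccc(CO[C@H]2[C@@H](C(C)C)CC[C@@](C)(C3CC3)[C@@H]2C(C)=O)cc1
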